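**Plan**

1. Retrosynthesis: cut the C3–O ester bond (acid from a Horner–Wadsworth–Emmons reaction on (E)-non-3-en-2-one), the C7=C11 bond (aldol with acetone), the C3–O/C4–H pair (back to a C3=C4 alkene) and the trans C10–H (back to a C9=C10 enol-ether enone).
2. The remaining cis-decalone contains C8(=O)–C7–C6–C5–C4=C3, a δ,ε-unsaturated ketone. Cutting C5–C6 and re-joining C3–C8 (retro oxy-Cope) gives a 2-vinylbicyclo[2.2.2]oct-5-en-2-ol, which falls apart into vinyl Grignard, a vinyl sulfone (bonds C10–C1 and C3–C2) and a cyclohexadienone.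
3. Enabling feature: C8, C9, C10, C5, C4 and C3 run contiguously through rings B and A, with oxygen on C8 and C9 and the methyls C14 and C15 on C5 and C4. This is the substitution pattern of 2-methoxy-4,5-dimethylphenol.
4. Forward: dearomatisation and cycloaddition build the bicycle (ring A carbons plus the C8–C9 bridge); the [3,3] shift closes ring B and creates quaternary C5; ring B is then adjusted, ring A oxygenated and the trienoate attached last.
5. Stereochemistry: absolute configuration from chiral-phase resolution of the cycloadduct; C5 relayed from bridgehead C10 by the suprafacial shift; C10 reset to trans by a Li/NH3 reduction; C9 by equilibration to the equatorial ether; C3 and C4 together by α-face syn hydroboration anti to C14.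

Key step: step 5

Conventions: the target's numbering is used throughout (ring A = C1, C2, C3, C4, C5, C10; ring B = C5, C6, C7, C8, C9, C10; C14 on C5, C15 on C4, C11 the isopropylidene carbon); β is the face of C14. Racemic compounds are drawn as the enantiomer that is carried on.
Assumption: 2-methoxy-4,5-dimethylphenol is used as a purchased phenol.

**Route**

Step 1
Reactants: 1 2-methoxy-4,5-dimethylphenol; 2 phenyl vinyl sulfone
Product: 4 racemic 3,3-dimethoxy-5,6-dimethyl-7-(phenylsulfonyl)bicyclo[2.2.2]oct-5-en-2-one (sulfonyl syn to the alkene bridge), via masked o-benzoquinone 3 (not isolated)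
Conditions: PhI(OAc)2 (1.1 equiv), 2 (5 equiv), MeOH, slow addition of 1, 0 °C → rt
Reagents that add atoms: methanol, CO
Why: Oxidative dearomatisation of the guaiacol by the trivalent iodine reagent in methanol gives the 6,6-dimethoxycyclohexa-2,4-dienone, which is trapped in situ by the excess dienophile in a Diels–Alder reaction that is normally ortho- and endo-selective for such dienones; the position and configuration of the sulfonyl carbon do not matter because that centre becomes CH2 in step 4.

Step 2
Reactants: 4 racemic sulfonyl bicyclooctenone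
Product: 5 (1R,4S,7S)-3,3-dimethoxy-5,6-dimethyl-7-(phenylsulfonyl)bicyclo[2.2.2]oct-5-en-2-one
Conditions: preparative SFC, amylose tris(3,5-dimethylphenylcarbamate) phase, CO2/MeOH, 35 °C
Reagents that add atoms: none
Why: Resolution by chromatography on a chiral stationary phase, which is routine for rigid aryl sulfonyl ketones of this kind; the sulfur atom should allow the absolute configuration of the crystalline enantiomer to be assigned by anomalous-dispersion X-ray analysis.

Step 3
Reactants: 5 enantiopure sulfonyl bicyclooctenone; 6 vinylmagnesium bromide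
Product: 7 (1R,2R,4S,7S)-3,3-dimethoxy-5,6-dimethyl-7-(phenylsulfonyl)-2-vinylbicyclo[2.2.2]oct-5-en-2-ol
Conditions: CH2=CHMgBr (3 equiv), THF, −78 → 0 °C; aq. NH4Cl
Reagents that add atoms: none
Why: Grignard 1,2-addition to a non-enolisable ketone, expected to occur on the carbonyl face flanked by the sp2 bridge and not the ethano bridge with its inward hydrogen, which places the vinyl group syn to the dimethyl-alkene bridge and sets the carbinol centre; any deprotonation next to the sulfone only consumes reagent.

Step 4
Reactants: 7 sulfonyl vinyl carbinol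
Product: 8 (1R,2R,4S)-3,3-dimethoxy-5,6-dimethyl-2-vinylbicyclo[2.2.2]oct-5-en-2-ol
Conditions: Na(Hg) (6% Na), Na2HPO4, MeOH/THF, −20 °C → rt
Reagents that add atoms: none
Why: Reductive desulfonylation by electron transfer from sodium amalgam cleaves the C–S bond of the secondary alkyl aryl sulfone, while the ketal, the tertiary alcohol and the unactivated alkenes should be inert; it is done after step 3 so that no α-ketal ketone meets the reducing metal.

Step 5
Reactants: 8 vinyl bicyclooctenol
Product: 11 cis-fused 9,9-dimethoxy-4,5β-dimethyldecal-3-en-8-one (10β-H), via potassium alkoxide 9 (not isolated), via potassium enolate 10 (not isolated)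
Conditions: KH (3 equiv), 18-crown-6 (1.5 equiv), THF, 0 °C → rt; aq. NH4Cl, −78 °C
Reagents that add atoms: none
Why: KH with the crown ether gives the dissociated alkoxide 9, whose 1,5-diene C6=C7–C8–C3–C4=C5 undergoes a charge-accelerated concerted [3,3] sigmatropic shift that forms C5–C6, breaks C3–C8 and delivers the C7–C8 enolate 10, protonated at C7 on work-up. The closest known reaction type is the anionic oxy-Cope rearrangement of 2-vinylbicyclo[2.2.2]oct-5-en-2-ols to cis-decalones. Ring B (C5–C6–C7–C8–C9–C10) closes by this sigmatropic bond formation through the boat-like array that the bicycle enforces, and the former cyclohexene ring is left as ring A. The new quaternary centre C5 is controlled by the suprafacial course: C6 can only reach the alkene face turned toward the C8–C9 bridge, so C14 ends up cis to the inherited bridgehead hydrogen on C10. The step needs the vinyl group syn to the C4=C5 bridge, which step 3 secures, and the enolate is regiodefined because C9 carries no hydrogen.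

Step 6
Reactants: 11 cis-decalone ketal
Product: 13 9-hydroxy-4,5β-dimethyl-decal-3,9(10)-dien-8-one (diosphenol), via cis-8,9-dione 12 (not isolated)
Conditions: 3 M HCl (aq), THF, 45 °C
Reagents that add atoms: water, O
Why: Acid-catalysed hydrolysis of the α-keto dimethyl ketal gives the 1,2-dione, which should tautomerise to the more substituted C9=C10 enol; this deliberately erases the cis C10 centre so that it can be set again under kinetic control.

Step 7
Reactants: 13 diosphenol
Product: 14 9-(methoxymethoxy)-4,5β-dimethyl-decal-3,9(10)-dien-8-one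
Conditions: MOMCl, i-Pr2NEt, CH2Cl2, 0 °C → rt
Reagents that add atoms: chloromethyl methyl ether, COCCl
Why: O-alkylation of the acidic enol with an α-chloro ether and a hindered amine gives the enol MOM ether, a group on O9 that tolerates dissolving metal, amide base, hydride and borane and has no tendency to migrate.

Step 8
Reactants: 14 enol-ether enone
Product: 16 trans-fused 9α-(methoxymethoxy)-4,5β-dimethyldecal-3-en-8-one (10α-H), via lithium C8-C9 enolate 15 (not isolated)
Conditions: Li (2.5 equiv), t-BuOH (1 equiv), NH3(l)/THF, −78 °C; isoprene; NH4Cl(s); then K2CO3, MeOH, rt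
Reagents that add atoms: none
Why: Birch-type dissolving-metal reduction of an angularly methylated octalone, in which the β-carbanion at C10 is protonated axially to give the trans ring fusion typical of this enone class; after the excess metal is destroyed, protonation at C9 and base equilibration should place the ether equatorial (9α), because a 9β substituent would be 1,3-diaxial to C14.

Step 9
Reactants: 16 trans-decalone
Product: 18 7α-(2-hydroxypropan-2-yl)-9α-(methoxymethoxy)-4,5β-dimethyl-10αH-decal-3-en-8-one, via lithium C7-C8 enolate 17 (not isolated)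
Conditions: LiN(i-Pr)2, THF, −78 °C; acetone, −78 °C; AcOH
Reagents that add atoms: acetone, CC(C)=O
Why: Kinetic deprotonation should occur at the C7 methylene and not at the hindered alkoxy-bearing C9 methine, and the enolate adds to acetone in an aldol addition; the new C7 centre (expected α, away from C14) is removed in step 10.

Step 10
Reactants: 18 aldol adduct
Product: 20 9α-(methoxymethoxy)-10αH-eremophila-3,7(11)-dien-8-one, via tertiary mesylate 19 (not isolated)
Conditions: MsCl, Et3N, CH2Cl2, 0 °C; then DBU, rt
Reagents that add atoms: none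
Why: Sulfene-type mesylation of the tertiary alcohol followed by base-promoted E1cB elimination through the C7 enolate should give the conjugated tetrasubstituted isopropylidene ketone in preference to the isopropenyl isomer.

Step 11
Reactants: 20 isopropylidene enone
Product: 21 9α-(methoxymethoxy)-10αH-eremophila-3,7(11)-dien-8β-ol
Conditions: NaBH4, CeCl3·7H2O, MeOH, −20 → 0 °C
Reagents that add atoms: none
Why: Luche 1,2-reduction masks the C8 carbonyl as an allylic alcohol so that the next step meets no ketone; axial hydride delivery is expected to give the 8β alcohol, a centre that is removed again in step 13.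

Step 12
Reactants: 21 dienol
Product: 23 9α-(methoxymethoxy)-10αH-eremophil-7(11)-ene-3α,8β-diol, via alkylborane borinate 22 (not isolated)
Conditions: 9-BBN (3 equiv B–H), THF, 65 °C; then 3 M NaOH, 30% H2O2, 0 °C → rt
Reagents that add atoms: hydrogen peroxide, OO
Why: Hydroboration–oxidation in which 9-BBN should add only to the trisubstituted C3=C4 alkene (tetrasubstituted C7=C11 is inert to it), with boron on C3 and from the α face opposite the axial C14 methyl of the trans-decalin, so that syn addition and oxidation with retention set 3α-OH and 4α-H (4β-methyl) together.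

Step 13
Reactants: 23 diol
Product: 24 3α-hydroxy-9α-(methoxymethoxy)-10αH-eremophil-7(11)-en-8-one
Conditions: MnO2 (activated, excess), CH2Cl2, rt
Reagents that add atoms: none
Why: Chemoselective allylic oxidation by MnO2 returns the C8 enone and should leave the saturated C3 carbinol untouched.

Step 14
Reactants: 25 (E)-non-3-en-2-one; 26 triethyl 4-phosphonocrotonate
Product: 28 ethyl (2E,4E,6E)-5-methyldodeca-2,4,6-trienoate, via lithiated phosphonate 27 (not isolated)
Conditions: LiN(SiMe3)2, THF, −78 °C; then 25, −78 → 0 °C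
Reagents that add atoms: none
Why: Vinylogous Horner–Wadsworth–Emmons olefination of the methyl ketone keeps the 2E and 6E geometries of the two partners and should form the new C4=C5 bond mainly E (heptenyl group trans to the ester chain); any 4Z isomer is removed by chromatography.

Step 15
Reactants: 28 ethyl trienoate
Product: 29 (2E,4E,6E)-5-methyldodeca-2,4,6-trienoic acid
Conditions: LiOH, THF/MeOH/H2O, rt; then 1 M HCl to pH 3
Reagents that add atoms: lithium hydroxide, [Li+].[OH-]
Why: Saponification by acyl substitution at the ester carbonyl, mild enough to leave the triene geometry intact.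

Step 16
Reactants: 24 C3 alcohol; 29 trienoic acid
Product: 31 9α-(methoxymethoxy)-8-oxo-10αH-eremophil-7(11)-en-3α-yl (2E,4E,6E)-5-methyldodeca-2,4,6-trienoate, via mixed anhydride 30 (not isolated)
Conditions: 2,4,6-trichlorobenzoyl chloride, Et3N, toluene, rt; then 24, DMAP, toluene, rt
Reagents that add atoms: none
Why: Yamaguchi esterification, in which DMAP transfers the trienoyl group from the mixed anhydride to the only free hydroxyl (equatorial C3–OH) without touching the C3–O bond, so the configuration is retained.

Step 17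
Reactants: 31 MOM-protected ester
Product: 32 9α-hydroxy-8-oxo-10αH-eremophil-7(11)-en-3α-yl (2E,4E,6E)-5-methyldodeca-2,4,6-trienoate (target)
Conditions: 3 M HCl (aq), THF, 40 °C
Reagents that add atoms: none
Why: Acid-catalysed hydrolysis of the formaldehyde acetal frees the 9α-hydroxyl; the conjugated ester and enone should tolerate these conditions, and C9 already has the equatorial configuration favoured next to the ketone.

**Compound list**

1 | 2-methoxy-4,5-dimethylphenol | COc1cc(C)c(C)cc1O | starting material
2 | phenyl vinyl sulfone | C=CS(=O)(=O)c1ccccc1 | starting material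
3 | 6,6-dimethoxy-3,4-dimethylcyclohexa-2,4-dien-1-one (masked o-benzoquinone) | COC1(OC)C=C(C)C(C)=CC1=O | intermediate
4 | racemic (1R*,4S*,7S*)-3,3-dimethoxy-5,6-dimethyl-7-(phenylsulfonyl)bicyclo[2.2.2]oct-5-en-2-one | O=C1C(OC)(OC)[C@H]2C[C@H](S(=O)(=O)c3ccccc3)[C@@H]1C(C)=C2C | intermediate
5 | (1R,4S,7S)-3,3-dimethoxy-5,6-dimethyl-7-(phenylsulfonyl)bicyclo[2.2.2]oct-5-en-2-one | O=C1C(OC)(OC)[C@H]2C[C@H](S(=O)(=O)c3ccccc3)[C@@H]1C(C)=C2C | intermediate
6 | vinylmagnesium bromide | C=C[Mg]Br | starting material
7 | (1R,2R,4S,7S)-3,3-dimethoxy-5,6-dimethyl-7-(phenylsulfonyl)-2-vinylbicyclo[2.2.2]oct-5-en-2-ol | C=C[C@]1(O)C(OC)(OC)[C@H]2C[C@H](S(=O)(=O)c3ccccc3)[C@@H]1C(C)=C2C | intermediate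
8 | (1R,2R,4S)-3,3-dimethoxy-5,6-dimethyl-2-vinylbicyclo[2.2.2]oct-5-en-2-ol (vinyl syn to the alkene bridge) | C=C[C@]1(O)C(OC)(OC)[C@H]2CC[C@@H]1C(C)=C2C | intermediate
9 | potassium alkoxide of 8 | C=C[C@]1([O-])C(OC)(OC)[C@H]2CC[C@@H]1C(C)=C2C.[K+] | intermediate
10 | potassium C7–C8 enolate of 11 | CC1=CCC[C@@H]2C(OC)(OC)C([O-])=CC[C@]12C.[K+] | intermediate
11 | cis-fused 9,9-dimethoxy-4,5β-dimethyldecal-3-en-8-one (10β-H); (4aS,8aS)-1,1-dimethoxy-4a,5-dimethyl-3,4,4a,7,8,8a-hexahydronaphthalen-2(1H)-one | CC1=CCC[C@@H]2C(OC)(OC)C(=O)CC[C@]12C | intermediate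
12 | cis-fused 4,5β-dimethyldecal-3-ene-8,9-dione (10β-H) | CC1=CCC[C@@H]2C(=O)C(=O)CC[C@]12C | intermediate
13 | diosphenol, (4aR)-1-hydroxy-4a,5-dimethyl-4,4a,7,8-tetrahydronaphthalen-2(3H)-one (C9 enol, C8 ketone, C3=C4 and C9=C10 alkenes) | CC1=CCCC2=C(O)C(=O)CC[C@]12C | intermediate
14 | (4aR)-1-(methoxymethoxy)-4a,5-dimethyl-4,4a,7,8-tetrahydronaphthalen-2(3H)-one | CC1=CCCC2=C(OCOC)C(=O)CC[C@]12C | intermediate
15 | lithium C8–C9 enolate, trans-fused (10α-H) | CC1=CCC[C@H]2C(OCOC)=C([O-])CC[C@]12C.[Li+] | intermediate
16 | trans-fused 9α-(methoxymethoxy)-4,5β-dimethyldecal-3-en-8-one (10α-H) | CC1=CCC[C@H]2[C@H](OCOC)C(=O)CC[C@]12C | intermediate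
17 | lithium C7–C8 enolate of 16 | CC1=CCC[C@H]2[C@H](OCOC)C([O-])=CC[C@]12C.[Li+] | intermediate
18 | 7α-(2-hydroxypropan-2-yl)-9α-(methoxymethoxy)-4,5β-dimethyl-10αH-decal-3-en-8-one | CC1=CCC[C@H]2[C@H](OCOC)C(=O)[C@H](C(C)(C)O)C[C@]12C | intermediate
19 | tertiary methanesulfonate of 18 | CC1=CCC[C@H]2[C@H](OCOC)C(=O)[C@H](C(C)(C)OS(C)(=O)=O)C[C@]12C | intermediate
20 | 9α-(methoxymethoxy)-10αH-eremophila-3,7(11)-dien-8-one | CC1=CCC[C@H]2[C@H](OCOC)C(=O)C(=C(C)C)C[C@]12C | intermediate
21 | 9α-(methoxymethoxy)-10αH-eremophila-3,7(11)-dien-8β-ol | CC1=CCC[C@H]2[C@H](OCOC)[C@@H](O)C(=C(C)C)C[C@]12C | intermediate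
22 | 3α-(9-borabicyclo[3.3.1]nonan-9-yl) 8-O-(9-borabicyclo[3.3.1]nonan-9-yl) adduct of 21 | C3CC4CCCC(C3)B4[C@@H]1CC[C@H]2[C@H](OCOC)[C@@H](OB3C4CCCC3CCC4)C(=C(C)C)C[C@]2(C)[C@H]1C | intermediate
23 | 9α-(methoxymethoxy)-10αH-eremophil-7(11)-ene-3α,8β-diol | O[C@@H]1CC[C@H]2[C@H](OCOC)[C@@H](O)C(=C(C)C)C[C@]2(C)[C@H]1C | intermediate
24 | 3α-hydroxy-9α-(methoxymethoxy)-10αH-eremophil-7(11)-en-8-one | O[C@@H]1CC[C@H]2[C@H](OCOC)C(=O)C(=C(C)C)C[C@]2(C)[C@H]1C | intermediate
25 | (E)-non-3-en-2-one | CCCCC/C=C/C(C)=O | starting material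
26 | triethyl 4-phosphonocrotonate, ethyl (E)-4-(diethoxyphosphoryl)but-2-enoate | CCOC(=O)/C=C/CP(=O)(OCC)OCC | starting material
27 | lithium salt of the C4 carbanion of 26 | CCOC(=O)/C=C/[CH-]P(=O)(OCC)OCC.[Li+] | intermediate
28 | ethyl (2E,4E,6E)-5-methyldodeca-2,4,6-trienoate | CCCCC/C=C/C(C)=C/C=C/C(=O)OCC | intermediate
29 | (2E,4E,6E)-5-methyldodeca-2,4,6-trienoic acid | CCCCC/C=C/C(C)=C/C=C/C(=O)O | intermediate
30 | (2E,4E,6E)-5-methyldodeca-2,4,6-trienoic 2,4,6-trichlorobenzoic anhydride | CCCCC/C=C/C(C)=C/C=C/C(=O)OC(=O)c1c(Cl)cc(Cl)cc1Cl | intermediate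
31 | 9α-(methoxymethoxy)-8-oxo-10αH-eremophil-7(11)-en-3α-yl (2E,4E,6E)-5-methyldodeca-2,4,6-trienoate | CCCCC/C=C/C(C)=C/C=C/C(=O)O[C@@H]1CC[C@H]2[C@H](OCOC)C(=O)C(=C(C)C)C[C@]2(C)[C@H]1C | intermediate
32 | (3R,4R,5R,9S,10R)-9-hydroxy-8-oxoeremophil-7(11)-en-3-yl (2E,4E,6E)-5-methyldodeca-2,4,6-trienoate, CNP0211657.1 | CCCCC/C=C/C(C)=C/C=C/C(=O)O[C@@H]1CC[C@H]2[C@H](O)C(=O)C(=C(C)C)C[C@]2(C)[C@H]1C | target

**Step count**

Total: 17 steps. Longest linear sequence: 15 steps (steps 1–13, 16 and 17, from phenol 1); the side-chain acid takes 2 steps (14 and 15).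

**Steps most likely to fail**

Step 8. If enolate 15 is protonated while lithium is still present, the α-alkoxy ketone can be reduced further (cleavage of the C9–O bond or reduction of the carbonyl). The fallback sets out from 14 and comes back at 16. The same metal reduction is run, but after the ammonia is evaporated the enolate is silylated with Me3SiCl/Et3N in THF and isolated as the silyl enol ether 9-(methoxymethoxy)-8-(trimethylsilyloxy)-4,5β-dimethyl-10αH-decala-3,8-diene F1, which cannot be over-reduced. K2CO3 in MeOH then releases ketone 16 and equilibrates C9, so the ketone never meets the metal.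

Step 12. The hindered C3=C4 alkene may hydroborate too slowly with 9-BBN, and a smaller borane would also attack the C7=C11 alkene or lose facial selectivity. The fallback sets out from 20 and comes back at 24, bypassing 21 and 23. Epoxidation with mCPBA (CH2Cl2, NaHCO3, 0 °C) should occur only at the electron-rich trisubstituted alkene and from the α face, giving 3α,4α-epoxy-9α-(methoxymethoxy)-10αH-eremophil-7(11)-en-8-one F2. Radical opening with Cp2TiCl (trivalent titanium, made from Cp2TiCl2 and Zn dust) in THF with 1,4-cyclohexadiene cleaves the C4–O bond to the tertiary radical. Hydrogen-atom transfer to C4 from the α face, opposite C14, would then give 24 with 3α-OH and 4β-methyl.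

Step 1. Self-dimerisation of dienone 3 may outrun cycloaddition to the electron-poor sulfone. The fallback sets out from 1 and comes back at 4. The oxidation is run in the presence of phenyl vinyl sulfide, an electron-rich dienophile that reacts with the electron-poor dienone in the inverse-demand sense with the same ortho/endo orientation, giving racemic 3,3-dimethoxy-5,6-dimethyl-7-(phenylthio)bicyclo[2.2.2]oct-5-en-2-one F3. Chemoselective sulfur oxidation (30% H2O2, catalytic Na2WO4, MeOH, rt) then gives sulfone 4 without epoxidising the alkene.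

**Further compounds**

F1 | step 8 | 9-(methoxymethoxy)-8-(trimethylsilyloxy)-4,5β-dimethyl-10αH-decala-3,8-diene | CC1=CCC[C@H]2C(OCOC)=C(O[Si](C)(C)C)CC[C@]12C
F2 | step 12 | 3α,4α-epoxy-9α-(methoxymethoxy)-10αH-eremophil-7(11)-en-8-one | O1[C@@H]2CC[C@H]3[C@H](OCOC)C(=O)C(=C(C)C)C[C@]3(C)[C@]12C
F3 | step 1 | racemic 3,3-dimethoxy-5,6-dimethyl-7-(phenylthio)bicyclo[2.2.2]oct-5-en-2-one | O=C1C(OC)(OC)[C@H]2C[C@H](Sc3ccccc3)[C@@H]1C(C)=C2C
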